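At 40 min I was to read the larch flask, and I had its own run and the colder, leaner elm run to go on.

common to all: X 0.050 M
- larch: J 0.05 mol%; temperature 25 °C; the very flask that is asked about, followed so far
- elm: J 0.034 mol%; temperature 20 °C; run made earlier
- flask: J 0.05 mol%; temperature 25 °C; time 40 min

| run | time / min | Q / % | X / % |
|---|---|---|---|
| larch | 2.00 | 4 | 56 |
| larch | 4.00 | 7 | 29 |
| larch | 6.00 | 16 | 21 |
| larch | 12.0 | 30 | 5 |
| larch | 25.0 | 34 | 2 |
| elm | 0.667 | 0 | 85 |
| elm | 2.00 | 0 | 72 |
| elm | 4.00 | 5 | 50 |
| elm | 6.00 | 5 | 39 |
| elm | 8.00 | 8 | 27 |

(each reading ± 2 percentage points)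

- Q, in percent of the X first charged, at 40 min
- the option that brings most further Q ("none" if no option brings more than 2 percentage points) (blue / red / green / amber / none)
- Q present, with what was taken out counted in, in percent of the X first charged, after green
- Q present, with what was taken out counted in, in percent of the X first charged, after amber

- blue: at 40 min raise the temperature by 15 K, then wait 12 min
- red: change nothing and wait 12 min more
- green: at 40 min add J, 100% of the amount charged, then wait 12 min
- amber: at 40 min take out 90% of the Q then present, then wait 12 min

I ordered the larch readings by speed. On the first rung, X fell at 0.309 min⁻¹ up to 4.00 min, a half-life of 2.24 min. Next came Q, which trailed X and reached 30% at 12.0 min. By 6.00 min a part of the charge had gone missing, 63.0%, and at 25.0 min it still stood at 64.0%. Of the X consumed by then, a share of 0.347 had become Q (the selectivity), so I gave the route to Q a rate constant of 0.107 min⁻¹.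

On the last rung stood what the final X reading allowed. That reading, 2%, lies within one scatter of zero, but I committed to it as a standing floor. My quantity was the drip, 2.6 percentage points, the Q that the route's rate constant makes from the X left standing during the further 12 min. At that pace the missing part would need 4.98 h, a far longer time than the half-life of X in larch, so Q should creep rather than stop.

I therefore reckoned 37.2% at 40 min. Taking the drip as fed by X, and Q as not returning, I put green and amber at 39.8%. Elm's X fell at 0.164 min⁻¹, a ratio of 1.89 for the gap from 20 °C to 25 °C, though elm also held less J. The rise of 15 K is 3 such gaps, so blue should bring 17 points, more than red, and blue was my choice.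

The forecast said 35%, best option none, and 35% after green and 35% after amber, holding that “By 40 min Q should therefore be about 35% and finished”.

The flask gave 38.5% and best option blue, with 10 points against 1.7 points for red, and 40.5% after green and 40.2% after amber.

    X → D (k = 0.101 min⁻¹, Ea = 79.0 kJ mol⁻¹)
    X ⇌ Z (K = 28.6, k = 0.193 min⁻¹, Ea = 87.0 kJ mol⁻¹, ΔH = −24.0 kJ mol⁻¹)
    J + D → J + Q (k = 9210 M⁻¹ min⁻¹, Ea = 43.0 kJ mol⁻¹)
    (constants at 25 °C)

X stood at 1.38% at 40.0 min with Z at 59.5%. Scaled to that X, the drip becomes 1.8 points, beside the 1.7 points that red gave. Blue over red was a factor of 6.07. I carried that factor to the neighbouring flask, the same charge run at 40 °C, where X stood at 1.32%. The drip, scaled to that X, that factor and the whole 40 min, added to the share, gives 69.0%; that flask held 63.5% Q.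

The data stem from a simulated flask with constants of no real substance; noise was put on by code.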